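Its constants are those of an exercise, and the outcome is calculated.

The pitfall in this flask is to set the dissolved gas equal to its saturation value and never ask what a small shortfall costs at the end of an exponential.

    gas phase ⇌ dissolved gas, rate k1*(csat - [dissolved gas]) (k1 = 11 s⁻¹, csat = 12 mM)
    starting material + dissolved gas → target (k2 = 4.6 M⁻¹ s⁻¹)
    dissolved gas + target → over-reacted product (k3 = 1.7 M⁻¹ s⁻¹)
    dissolved gas ⇌ dormant form (K4 = 86, k4 = 0.10 s⁻¹)
    crystals ⇌ target, rate k5*(cs5 - [target]) while solid is left; crystals form when [target] > cs5 (cs5 = 1.9 mM, k5 = 5.6 s⁻¹)

starting material 0.050 M; gas phase 12 mM (held); time 30 s

- amounts and yields of target count crystals too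
- given per volume of solution although it is solid: crystals
- at the start none of the gas is dissolved
- run time (flask): 30 s

- winter: doubling the solubility in step 5, all else as stated
- spring: doubling the dissolution coefficient of step 5, all else as stated
- dawn: doubling the transfer coefficient of step 1, all else as stated
- summer: doubling the saturation concentration of gas phase, all else as stated

- amount of target and crystals together at 30 s, in percent of the starting material charged
- the change that raises the amount of target and crystals together at 30 s, in percent of the starting material charged most ("none" if none brings more than 2 percentage points) (winter / spring / dawn / summer / none)
- amount of target and crystals together at 30 s, in percent of the starting material charged, after summer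

I work in logarithms. Gas transfer refills the solution much faster than the target-forming step empties it, at 11 s⁻¹ against 0.230 s⁻¹, so I first put c(dissolved gas) at 12 mM. The starting material then decays pseudo-first-order and falls one power of ten every 41.7 s. Crystals hold c(target) near the solubility of 1.9 mM, because passing the 2.76 mM s⁻¹ of target formed into crystals at a coefficient of 5.6 s⁻¹ takes an excess of 0.493 mM, less than that solubility. Over-reaction therefore runs at a steady rate, and whatever is neither left nor over-reacted is the answer.

The weak link is the gas. I set what transfer brings in equal to what the target-forming step at the full charge and the dormant step carry off, reading the constant of the dormant step as its forward one. That gives c(dissolved gas) = 11.7 mM and 42.9 s: this is the decade time, the time in which the starting material falls by one power of ten at the gas level that transfer can sustain.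

| | gas at saturation | gas reforged | summer |
|---|---|---|---|
| decade time | 41.7 s | 42.9 s | 21.5 s |
| starting material left | 19.1% | 20.0% | 4.01% |
| over-reacted | 2.33% | 2.26% | 4.52% |
| target and crystals | 78.6% | 77.7% | 91.5% |

I commit to 77.7% and to summer, which doubles the gas. Winter instead doubles the over-reaction, and dawn moves the decade time to 42.3 s.

The forecast gives 77.7%, summer and 90.8%, on the ground that “Fast gas transfer holds the dissolved gas close to saturation”. Its first figure stands 0.0087 percentage points below mine, and its last 0.70 points below mine.

In the flask the simulation gives 77.7% at 30 s, with 20% of the starting material left and 2.51% over-reacted; summer brings 13 points and reaches 91.0%, so the forecast stands. Its first figure moves by 5 points with the reading time at 25.6 s or 35.9 s, and by as much with the starting material down at 0.0146 M. The neighbouring flask is the same one read at 50 s, which is 1.17 decade times, so I reckon 6.85% left, 3.76% over-reacted and 89.4% target with crystals. Its run holds 6.6% starting material, 4.08% over-reacted product and 89.3% target with crystals.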